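**Plan**

1. Retrosynthetic cuts: the C7–C8 bond of the two-carbon tether (made as an alkene by Horner–Wadsworth–Emmons olefination, then saturated); both C–O bonds of the 1,2-dioxane (C3–O by SN2 on a mesylate, C6–O by perhydrolysis of an epoxide); C2–C3 (crotylation); and, in the carbocycle, the two bonds that flank the methyl-bearing enone carbon C2'.
2. Enabling feature: the six-membered carbocycle holds the unit O=C3'–C2'(CH3)=C1', with C1' bound to the quaternary C6'(CH3)2. Atoms C3', C1', C6', C5', C4' are a cyclopentanone enol ether, and C2' with its methyl is a single chloro(methyl)carbene carbon inserted between C3' and C1'.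
3. Fragment A: the carbocycle arises first (five-membered ring, transient cyclopropane, then six-membered ring), followed by bromination of the C1' methyl and an Arbuzov reaction.
4. Fragment B: geranyl acetate supplies C3–C7 and the C6 methyl, and the crotyl unit supplies C1, C2 and the C2 methyl. The 1,2-dioxane is the second ring to form. The vinyl group becomes the ester and the glycol becomes the C7 aldehyde. Fragments A and B are joined at C7=C8, and diimide saturates that alkene.
5. Stereochemistry: C2 and C3 come from a reagent-controlled Brown anti-crotylation (C3 is then inverted in the ring closure); C6 comes from a Sharpless asymmetric epoxidation and is inverted in the perhydrolysis.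

Key step: step 2

Numbering used in the text: chain C1 (ester carbon) to C8; ring carbons C1' (bears the tether), C2' (CH3), C3' (C=O), C6' (CMe2).
Assumption: molybdenum-catalysed perhydrolysis of the acyclic trisubstituted epoxide is taken to proceed with inversion at the tertiary carbon, as it does for cyclic trisubstituted epoxides.

**Route**

Step 1
Reactants: 1 2,3-dimethylcyclopent-2-en-1-one
Product: 2 trimethyl[(2,3,3-trimethylcyclopent-1-en-1-yl)oxy]silane
Conditions: Me2CuLi (MeLi, CuI), TMSCl, Et3N, Et2O, −78 → 0 °C
Reagents that add atoms: lithium dimethylcuprate, [Li+].C[Cu-]C; chlorotrimethylsilane, C[Si](C)(C)Cl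
Why: TMSCl-accelerated conjugate addition of the Gilman cuprate builds the quaternary carbon, and O-silylation of the resulting enolate fixes the tetrasubstituted enol double bond between the former carbonyl carbon and the methyl-bearing carbon as a single regioisomer.

Step 2
Reactants: 2 trimethyl[(2,3,3-trimethylcyclopent-1-en-1-yl)oxy]silane
Product: 4 2,3,4,4-tetramethylcyclohex-2-en-1-one, via chlorocyclopropane adduct 3 (not isolated)
Conditions: CH3CHCl2, n-BuLi, Et2O, −40 °C → rt; then PhMe, 110 °C
Reagents that add atoms: 1,1-dichloroethane, CC(Cl)Cl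
Why: n-BuLi converts 1,1-dichloroethane into 1,1-dichloroethyllithium, which loses LiCl and transfers chloro(methyl)carbene to the electron-rich enol double bond of 2 in a concerted [2+1] cheletropic addition that closes the cyclopropane of 3; on heating, the C–Cl bond ionises in concert with disrotatory two-electron electrocyclic opening of the bond shared by the two rings (cyclopropyl to allyl cation), pushed by the siloxy oxygen, and chloride removes silicon to release the enone. The closest known reaction type is the halocarbene ring enlargement of cyclic silyl enol ethers to 2-substituted cycloalk-2-enones. The six-membered ring therefore arises by one-carbon enlargement of the five-membered ring: the carbene carbon becomes C2 with its methyl, and the two former enol carbons become C1 (C=O) and C3. No stereocentre remains, so the stereoisomers of 3 converge on achiral 4. The required regiochemistry (new carbon between the carbonyl carbon and the carbon next to the quaternary centre) is secured by the enol ether position fixed in step 1, and chemoselectivity by the enol ether being the only alkene. Only the adduct with chlorine syn to the five-membered ring can open in the allowed disrotatory sense, and the carbenoid is expected to place chlorine there preferentially.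

Step 3
Reactants: 4 2,3,4,4-tetramethylcyclohex-2-en-1-one
Product: 5 3-(bromomethyl)-2,4,4-trimethylcyclohex-2-en-1-one
Conditions: NBS, AIBN (cat.), PhCF3, 80 °C
Reagents that add atoms: N-bromosuccinimide, O=C1CCC(=O)N1Br
Why: Wohl–Ziegler bromination should favour the C3 methyl, because hydrogen abstraction there gives a radical delocalised through the C=C bond into the carbonyl (gamma position), the ring gamma carbon is quaternary, and the C2 methyl gives only a cross-conjugated allyl radical.

Step 4
Reactants: 5 3-(bromomethyl)-2,4,4-trimethylcyclohex-2-en-1-one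
Product: 6 diethyl [(2,6,6-trimethyl-3-oxocyclohex-1-en-1-yl)methyl]phosphonate
Conditions: P(OEt)3, PhMe, 110 °C
Reagents that add atoms: triethyl phosphite, CCOP(OCC)OCC
Why: Michaelis–Arbuzov reaction of the primary allylic bromide (SN2 by phosphorus, then dealkylation by bromide) gives the vinylogous keto phosphonate.

Step 5
Reactants: 7 geranyl acetate, (2E)-3,7-dimethylocta-2,6-dien-1-yl acetate
Product: 8 (2E)-3-methyl-6-oxohex-2-en-1-yl acetate
Conditions: O3 (1 equiv), CH2Cl2, pyridine, −78 °C; then Me2S
Reagents that add atoms: ozone, [O-][O+]=O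
Why: selective ozonolysis cleaves the remote, more electron-rich trisubstituted alkene, while the alkene next to the allylic acetate is inductively deactivated and should survive.

Step 6
Reactants: 8 (2E)-3-methyl-6-oxohex-2-en-1-yl acetate
Product: 9 (2E,6R,7S)-6-hydroxy-3,7-dimethylnona-2,8-dien-1-yl acetate
Conditions: trans-2-butene, n-BuLi, KOtBu, THF, −78 → −45 °C; (−)-Ipc2BOMe; BF3·OEt2; then 8, −78 °C; NaBO3·4H2O, THF/H2O, rt
Reagents that add atoms: (E)-crotyldiisopinocampheylborane (made in the flask from trans-2-butene, C/C=C/C), C/C=C/CB([C@@H]1C[C@@H]2C[C@@H](C2(C)C)[C@H]1C)[C@@H]1C[C@@H]2C[C@@H](C2(C)C)[C@H]1C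
Why: Brown crotylboration through a closed Zimmerman–Traxler chair gives the anti relationship from the (E)-crotyl geometry, and the isopinocampheyl groups derived from (−)-Ipc2BOMe direct addition to the Si face of the aldehyde, which sets the carbinol carbon (R, later C3) and the methyl-bearing carbon (S, later C2).

Step 7
Reactants: 9 (2E,6R,7S)-6-hydroxy-3,7-dimethylnona-2,8-dien-1-yl acetate
Product: 10 (2E,6R,7S)-6-(methanesulfonyloxy)-3,7-dimethylnona-2,8-dien-1-yl acetate
Conditions: MsCl, Et3N, CH2Cl2, 0 °C
Reagents that add atoms: methanesulfonyl chloride, CS(Cl)(=O)=O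
Why: sulfonylation of the only free hydroxyl installs the leaving group with retention, because the C–O bond is not touched.

Step 8
Reactants: 10 (2E,6R,7S)-6-(methanesulfonyloxy)-3,7-dimethylnona-2,8-dien-1-yl acetate
Product: 11 (3S,4R,7E)-9-hydroxy-3,7-dimethylnona-1,7-dien-4-yl methanesulfonate
Conditions: K2CO3 (cat.), MeOH, 0 °C
Reagents that add atoms: none
Why: base-catalysed transesterification removes the primary allylic acetate, and the secondary mesylate should be inert to cold methanolic carbonate.

Step 9
Reactants: 11 (3S,4R,7E)-9-hydroxy-3,7-dimethylnona-1,7-dien-4-yl methanesulfonate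
Product: 12 (3S,4R)-6-[(2R,3R)-3-(hydroxymethyl)-2-methyloxiran-2-yl]-3-methylhex-1-en-4-yl methanesulfonate
Conditions: Ti(OiPr)4, D-(−)-diethyl tartrate, t-BuOOH, 4 Å MS, CH2Cl2, −20 °C
Reagents that add atoms: tert-butyl hydroperoxide, CC(C)(C)OO
Why: Sharpless asymmetric epoxidation acts only on the allylic alcohol alkene, and the D-(−)-tartrate ligand delivers oxygen to the face that gives the (2R,3R)-epoxide, which sets the future C6 under reagent control.

Step 10
Reactants: 12 (3S,4R)-6-[(2R,3R)-3-(hydroxymethyl)-2-methyloxiran-2-yl]-3-methylhex-1-en-4-yl methanesulfonate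
Product: 13 (3S,4R,7S,8R)-7-hydroperoxy-8,9-dihydroxy-3,7-dimethylnon-1-en-4-yl methanesulfonate
Conditions: H2O2 (anhydrous, Et2O), H3PMo12O40 (cat.), 0 °C → rt
Reagents that add atoms: hydrogen peroxide, OO
Why: molybdenum-catalysed perhydrolysis opens the activated epoxide at the tertiary carbon (better able to carry positive charge and remote from the deactivating CH2OH) in an SN2-like manner with inversion, which gives the tertiary hydroperoxide with the C6 configuration of the target.

Step 11
Reactants: 13 (3S,4R,7S,8R)-7-hydroperoxy-8,9-dihydroxy-3,7-dimethylnon-1-en-4-yl methanesulfonate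
Product: 14 (1R)-1-[(3S,6S)-6-[(2S)-but-3-en-2-yl]-3-methyl-1,2-dioxan-3-yl]ethane-1,2-diol
Conditions: KOtBu (1.05 equiv), 18-crown-6, THF, 0 °C
Reagents that add atoms: none
Why: intramolecular alkylation of the hydroperoxide: the peroxy anion (more acidic than the alcohols and an alpha-effect nucleophile) displaces the secondary mesylate in a 6-exo-tet SN2 reaction with inversion, which closes the 1,2-dioxane and sets C3.

Step 12
Reactants: 14 (1R)-1-[(3S,6S)-6-[(2S)-but-3-en-2-yl]-3-methyl-1,2-dioxan-3-yl]ethane-1,2-diol
Product: 16 (2R)-2-[(3S,6S)-6-[(1R)-1,2-dihydroxyethyl]-6-methyl-1,2-dioxan-3-yl]propanoic acid, via dioxanylpropanal 15 (not isolated)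
Conditions: O3, MeCN/H2O, 0 °C; then NaClO2, NaH2PO4, 2-methylbut-2-ene, 0 °C → rt
Reagents that add atoms: ozone, [O-][O+]=O; sodium chlorite, [Na+].[O-]Cl=O
Why: ozonolysis in aqueous medium (water captures the carbonyl oxide and gives the aldehyde directly) followed in the same flask by Pinnick oxidation converts the vinyl group into the acid under weakly acidic conditions, so the epimerisable beta-peroxy aldehyde is never isolated and the O–O bond and the glycol stay intact.

Step 13
Reactants: 16 (2R)-2-[(3S,6S)-6-[(1R)-1,2-dihydroxyethyl]-6-methyl-1,2-dioxan-3-yl]propanoic acid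
Product: 17 methyl (2R)-2-[(3S,6S)-6-[(1R)-1,2-dihydroxyethyl]-6-methyl-1,2-dioxan-3-yl]propanoate
Conditions: TMSCHN2, PhMe/MeOH, 0 °C
Reagents that add atoms: (trimethylsilyl)diazomethane, C[Si](C)(C)C=[N+]=[N-]
Why: O-methylation of the carboxylic acid by the diazoalkane proceeds without base, so C2 and the base-sensitive beta-peroxy ester are not put at risk.

Step 14
Reactants: 17 methyl (2R)-2-[(3S,6S)-6-[(1R)-1,2-dihydroxyethyl]-6-methyl-1,2-dioxan-3-yl]propanoate
Product: 18 methyl (2R)-2-[(3S,6S)-6-formyl-6-methyl-1,2-dioxan-3-yl]propanoate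
Conditions: NaIO4, THF/H2O (pH 7), 0 °C
Reagents that add atoms: none
Why: Malaprade glycol cleavage removes the extra carbon and leaves a non-enolisable alpha-peroxy aldehyde on the quaternary C6, whose configuration cannot be lost.

Step 15
Reactants: 6 diethyl [(2,6,6-trimethyl-3-oxocyclohex-1-en-1-yl)methyl]phosphonate; 18 methyl (2R)-2-[(3S,6S)-6-formyl-6-methyl-1,2-dioxan-3-yl]propanoate
Product: 19 methyl (2R)-2-[(3S,6S)-6-methyl-6-[(E)-2-(2,6,6-trimethyl-3-oxocyclohex-1-en-1-yl)ethenyl]-1,2-dioxan-3-yl]propanoate
Conditions: 6, NaH (1.0 equiv), THF, 0 °C; then 18, −78 → 0 °C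
Reagents that add atoms: none
Why: Horner–Wadsworth–Emmons olefination: the preformed, weakly basic vinylogous phosphonate anion adds through its phosphorus-bearing carbon to the non-enolisable aldehyde and eliminates phosphate to give the (E)-dienone, with no free strong base left to attack the beta-peroxy ester.

Step 16
Reactants: 19 methyl (2R)-2-[(3S,6S)-6-methyl-6-[(E)-2-(2,6,6-trimethyl-3-oxocyclohex-1-en-1-yl)ethenyl]-1,2-dioxan-3-yl]propanoate
Product: 20 methyl diacarnoate A, methyl (2R)-2-[(3S,6R)-6-methyl-6-[2-(2,6,6-trimethyl-3-oxocyclohex-1-en-1-yl)ethyl]-1,2-dioxan-3-yl]propanoate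
Conditions: KO2CN=NCO2K, AcOH, CH2Cl2/MeOH, 0 °C → rt
Reagents that add atoms: none
Why: diimide reduction transfers two hydrogens in a concerted syn fashion to the disubstituted C7=C8 alkene, while the tetrasubstituted enone alkene is too hindered to react and the O–O bond is not reduced by diimide.

**Compound list**

1 | 2,3-dimethylcyclopent-2-en-1-one | CC1=C(C)C(=O)CC1 | starting material
2 | trimethyl[(2,3,3-trimethylcyclopent-1-en-1-yl)oxy]silane | CC1=C(O[Si](C)(C)C)CCC1(C)C | intermediate
3 | 6-chloro-1,2,2,6-tetramethyl-5-(trimethylsilyloxy)bicyclo[3.1.0]hexane (mixture of stereoisomers, not isolated) | CC1(Cl)C2(O[Si](C)(C)C)CCC(C)(C)C12C | intermediate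
4 | 2,3,4,4-tetramethylcyclohex-2-en-1-one | CC1=C(C)C(C)(C)CCC1=O | intermediate
5 | 3-(bromomethyl)-2,4,4-trimethylcyclohex-2-en-1-one | CC1=C(CBr)C(C)(C)CCC1=O | intermediate
6 | diethyl [(2,6,6-trimethyl-3-oxocyclohex-1-en-1-yl)methyl]phosphonate | CCOP(=O)(CC1=C(C)C(=O)CCC1(C)C)OCC | intermediate
7 | geranyl acetate, (2E)-3,7-dimethylocta-2,6-dien-1-yl acetate | CC(C)=CCC/C(C)=C/COC(C)=O | starting material
8 | (2E)-3-methyl-6-oxohex-2-en-1-yl acetate | O=CCC/C(C)=C/COC(C)=O | intermediate
9 | (2E,6R,7S)-6-hydroxy-3,7-dimethylnona-2,8-dien-1-yl acetate | C=C[C@H](C)[C@H](O)CC/C(C)=C/COC(C)=O | intermediate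
10 | (2E,6R,7S)-6-(methanesulfonyloxy)-3,7-dimethylnona-2,8-dien-1-yl acetate | C=C[C@H](C)[C@H](OS(C)(=O)=O)CC/C(C)=C/COC(C)=O | intermediate
11 | (3S,4R,7E)-9-hydroxy-3,7-dimethylnona-1,7-dien-4-yl methanesulfonate | C=C[C@H](C)[C@H](OS(C)(=O)=O)CC/C(C)=C/CO | intermediate
12 | (3S,4R)-6-[(2R,3R)-3-(hydroxymethyl)-2-methyloxiran-2-yl]-3-methylhex-1-en-4-yl methanesulfonate | C=C[C@H](C)[C@H](OS(C)(=O)=O)CC[C@]1(C)[C@@H](CO)O1 | intermediate
13 | (3S,4R,7S,8R)-7-hydroperoxy-8,9-dihydroxy-3,7-dimethylnon-1-en-4-yl methanesulfonate | C=C[C@H](C)[C@H](OS(C)(=O)=O)CC[C@@](C)([C@H](O)CO)OO | intermediate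
14 | (1R)-1-[(3S,6S)-6-[(2S)-but-3-en-2-yl]-3-methyl-1,2-dioxan-3-yl]ethane-1,2-diol | C=C[C@H](C)[C@@H]1CC[C@@](C)([C@H](O)CO)OO1 | intermediate
15 | (2R)-2-[(3S,6S)-6-[(1R)-1,2-dihydroxyethyl]-6-methyl-1,2-dioxan-3-yl]propanal (not isolated) | O=C[C@H](C)[C@@H]1CC[C@@](C)([C@H](O)CO)OO1 | intermediate
16 | (2R)-2-[(3S,6S)-6-[(1R)-1,2-dihydroxyethyl]-6-methyl-1,2-dioxan-3-yl]propanoic acid | OC(=O)[C@H](C)[C@@H]1CC[C@@](C)([C@H](O)CO)OO1 | intermediate
17 | methyl (2R)-2-[(3S,6S)-6-[(1R)-1,2-dihydroxyethyl]-6-methyl-1,2-dioxan-3-yl]propanoate | COC(=O)[C@H](C)[C@@H]1CC[C@@](C)([C@H](O)CO)OO1 | intermediate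
18 | methyl (2R)-2-[(3S,6S)-6-formyl-6-methyl-1,2-dioxan-3-yl]propanoate | COC(=O)[C@H](C)[C@@H]1CC[C@@](C)(C=O)OO1 | intermediate
19 | methyl (2R)-2-[(3S,6S)-6-methyl-6-[(E)-2-(2,6,6-trimethyl-3-oxocyclohex-1-en-1-yl)ethenyl]-1,2-dioxan-3-yl]propanoate | COC(=O)[C@H](C)[C@@H]1CC[C@@](C)(/C=C/C2=C(C)C(=O)CCC2(C)C)OO1 | intermediate
20 | methyl diacarnoate A, methyl (2R)-2-[(3S,6R)-6-methyl-6-[2-(2,6,6-trimethyl-3-oxocyclohex-1-en-1-yl)ethyl]-1,2-dioxan-3-yl]propanoate | COC(=O)[C@H](C)[C@@H]1CC[C@@](C)(CCC2=C(C)C(=O)CCC2(C)C)OO1 | target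

**Step count and risks**

Total step count: 16. Longest linear sequence: 12 steps (7 to 20, steps 5 to 16).

Steps most likely to fail:

Step 2. The carbenoid may be captured poorly by the hindered tetrasubstituted enol ether (competing 1,2-hydrogen shift of the carbene to vinyl chloride), and part of the adduct may carry chlorine on the face that cannot open. Fallback: from 2, dibromocarbene (CHBr3, KOtBu, pentane, 0 °C), which always places one halogen syn to the five-membered ring, should give 6,6-dibromo-1,2,2-trimethyl-5-(trimethylsilyloxy)bicyclo[3.1.0]hexane F1. Thermal ring enlargement (PhMe, 110 °C) then gives 2-bromo-3,4,4-trimethylcyclohex-2-en-1-one F2. Suzuki–Miyaura methylation (trimethylboroxine, Pd(PPh3)4, K2CO3, dioxane, 100 °C) comes back to the route at 4.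

Step 11. Under base, the beta-hydroxy hydroperoxide may fragment by C–C cleavage, or the mesylate may undergo E2 elimination, before the peroxy anion closes the ring. Fallback: the order of the two C–O bond formations is reversed, which also removes the dependence on step 10. From 12, the secondary mesylate is displaced first by hydrogen peroxide (50% H2O2, CsOH·H2O, DMF, 0 °C, SN2 with inversion) to give [(2R,3R)-3-[(3S,4S)-3-hydroperoxy-4-methylhex-5-en-1-yl]-3-methyloxiran-2-yl]methanol F3. Acid catalysis (camphorsulfonic acid, CH2Cl2, 0 °C) then lets the secondary hydroperoxide open the epoxide at its tertiary carbon in a 6-exo manner with inversion, and the route is rejoined at 14.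

Step 3. Radical bromination may be unselective between the C3 methyl, the C2 methyl and the position next to the carbonyl. Fallback: from 4, soft enolisation under equilibrating conditions (TMSCl, NaI, Et3N, MeCN) should give the linear dienoxysilane trimethyl[(2,4,4-trimethyl-3-methylidenecyclohex-1-en-1-yl)oxy]silane F4. Ionic bromination with NBS (THF, −78 °C) at its unhindered exocyclic terminus comes back to the route at 5.

**Further compounds**

F1 | step 2 | 6,6-dibromo-1,2,2-trimethyl-5-(trimethylsilyloxy)bicyclo[3.1.0]hexane | BrC1(Br)C2(O[Si](C)(C)C)CCC(C)(C)C12C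
F2 | step 2 | 2-bromo-3,4,4-trimethylcyclohex-2-en-1-one | CC1=C(Br)C(=O)CCC1(C)C
F3 | step 11 | [(2R,3R)-3-[(3S,4S)-3-hydroperoxy-4-methylhex-5-en-1-yl]-3-methyloxiran-2-yl]methanol | C=C[C@H](C)[C@@H](OO)CC[C@]1(C)[C@@H](CO)O1
F4 | step 3 | trimethyl[(2,4,4-trimethyl-3-methylidenecyclohex-1-en-1-yl)oxy]silane | C=C1C(C)=C(O[Si](C)(C)C)CCC1(C)C
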